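**Assumption:** the target SMILES has no stereocentre and no stereo-defined acyclic double bond, so the compound is achiral and no enantiocontrol is needed. 4-(Benzyloxy)-3-methoxyphenol, umbelliferone, triethyl phosphonoacetate and p-ABSA are taken as commercial.

## Retrosynthetic overview

1. Target 11 comes from its 6-O-benzyl ether 10 by a late Lewis-acid debenzylation.
2. The central pyranone of 10 is closed last: C3=C4 by Horner–Wadsworth–Emmons olefination and O1–C2 by lactonisation, from salicylaldehyde 7 and α-aryloxy phosphonoacetate 4, with light correcting the alkene geometry.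
3. Key step: the C3–O–aryl bond is made by Rh-carbenoid O–H insertion of diazophosphonoacetate 2 into umbelliferone 3, not by Ullmann/SNAr coupling of two coumarins and not by the aryloxyacetic acid/Perkin condensation.
4. 7 comes from ortho-formylation of phenol 5; 2 comes from diazo transfer to triethyl phosphonoacetate 1.
5. Ring order: the umbelliferone ring is bought intact; the 6,7-dioxygenated coumarin ring is formed in step 4.

## Route

Step 1
Reactants: 1 triethyl phosphonoacetate
Product: 2 triethyl diazophosphonoacetate (ethyl 2-diazo-2-(diethoxyphosphoryl)acetate)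
Conditions: p-ABSA (1.1 equiv), DBU (1.3 equiv), MeCN, 0 °C → rt
Reagents that add atoms: 4-acetamidobenzenesulfonyl azide (p-ABSA), CC(=O)Nc1ccc(cc1)S(=O)(=O)N=[N+]=[N-]
Why: Regitz diazo transfer, in which DBU deprotonates the doubly activated P(O)/CO2Et methylene (pKa about 18–19 in DMSO, more acidic than the aryl acetates routinely diazotised this way), the carbanion attacks the terminal azide nitrogen and the triazene collapses to the diazo compound and the sulfonamide.

Step 2
Reactants: 2 triethyl diazophosphonoacetate; 3 umbelliferone (7-hydroxy-2H-chromen-2-one)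
Product: 4 ethyl 2-(diethoxyphosphoryl)-2-[(2-oxo-2H-chromen-7-yl)oxy]acetate (racemic)
Conditions: Rh2(OAc)4 (2 mol %), PhMe/ClCH2CH2Cl (1:1), 90 °C, slow addition of 2 to 3 (1.3 equiv)
Reagents that add atoms: none
Why: Rh(II)-carbenoid O–H insertion, in which the acceptor/acceptor carbenoid from 2 is captured by the phenolic oxygen of 3 (oxonium ylide, then 1,2-proton shift) in preference to the electron-poor coumarin C3=C4 bond, as precedented for diazophosphonoacetates with phenols; the new C–H stereocentre is racemic and is erased in step 4.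

Step 3
Reactants: 5 4-(benzyloxy)-3-methoxyphenol
Product: 7 5-(benzyloxy)-2-hydroxy-4-methoxybenzaldehyde, via 4-(benzyloxy)-2-(hydroxymethyl)-5-methoxyphenol 6 (not isolated)
Conditions: MgCl2 (2 equiv), Et3N (4 equiv), (CH2O)n (6 equiv), MeCN, reflux; then 1 M HCl
Reagents that add atoms: paraformaldehyde (reacts as formaldehyde), C=O
Why: Casnati–Skattebøl ortho-formylation, in which the magnesium phenoxide delivers formaldehyde only ortho to OH, at the position para to OMe and not flanked by it, and the salicyl alkoxide 6 is oxidised in situ by a second formaldehyde through Oppenauer-type hydride transfer, as with other 3,4-dialkoxyphenols.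

Step 4
Reactants: 4 ethyl 2-(diethoxyphosphoryl)-2-[(2-oxo-2H-chromen-7-yl)oxy]acetate; 7 5-(benzyloxy)-2-hydroxy-4-methoxybenzaldehyde
Product: 10 6-(benzyloxy)-7-methoxy-3-[(2-oxo-2H-chromen-7-yl)oxy]-2H-chromen-2-one, via ethyl (Z)-3-[5-(benzyloxy)-2-hydroxy-4-methoxyphenyl]-2-[(2-oxo-2H-chromen-7-yl)oxy]prop-2-enoate 8 (not isolated), via ethyl (E)-3-[5-(benzyloxy)-2-hydroxy-4-methoxyphenyl]-2-[(2-oxo-2H-chromen-7-yl)oxy]prop-2-enoate 9 (not isolated)
Conditions: DBU (3 equiv), LiCl (1.5 equiv), MeCN, 0 °C → rt; then dilute to 0.01 M, hν (365 nm LED), rt; aq. HCl work-up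
Reagents that add atoms: none
Why: Horner–Wadsworth–Emmons olefination (Masamune–Roush conditions) gives both enol-ether geometries, the E isomer 9 (aryl cis to CO2Et) lactonises at once as its phenoxide, and 365 nm light converts the Z isomer 8 into 9 by the classical o-hydroxycinnamate photoisomerisation–lactonisation, so both funnel irreversibly into 10, which has no stereocentre.

Step 5
Reactants: 10 6-(benzyloxy)-7-methoxy-3-[(2-oxo-2H-chromen-7-yl)oxy]-2H-chromen-2-one
Product: 11 6-hydroxy-7-methoxy-3-[(2-oxo-2H-chromen-7-yl)oxy]-2H-chromen-2-one (target)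
Conditions: BCl3 (1 M in CH2Cl2, 3 equiv), C6HMe5 (5 equiv), CH2Cl2, −78 °C; then H2O/NaHCO3
Reagents that add atoms: none
Why: Lewis-acid debenzylation with a cation scavenger, in which BCl3 at −78 °C ionises only the benzyl–oxygen bond and pentamethylbenzene traps the benzyl cation by Friedel–Crafts alkylation, leaving the aryl methyl ether, the enol diaryl ether, both lactones and both C3=C4 bonds (which hydrogenolysis would endanger) untouched.

## Compound list

1 | triethyl phosphonoacetate | CCOC(=O)CP(=O)(OCC)OCC | starting material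
2 | triethyl diazophosphonoacetate | CCOC(=O)C(=[N+]=[N-])P(=O)(OCC)OCC | intermediate
3 | umbelliferone (7-hydroxy-2H-chromen-2-one) | Oc1ccc2ccc(=O)oc2c1 | starting material
4 | ethyl 2-(diethoxyphosphoryl)-2-[(2-oxo-2H-chromen-7-yl)oxy]acetate (racemic) | CCOC(=O)C(Oc1ccc2ccc(=O)oc2c1)P(=O)(OCC)OCC | intermediate
5 | 4-(benzyloxy)-3-methoxyphenol | COc1cc(O)ccc1OCc1ccccc1 | starting material
6 | 4-(benzyloxy)-2-(hydroxymethyl)-5-methoxyphenol | COc1cc(O)c(CO)cc1OCc1ccccc1 | intermediate
7 | 5-(benzyloxy)-2-hydroxy-4-methoxybenzaldehyde | COc1cc(O)c(C=O)cc1OCc1ccccc1 | intermediate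
8 | ethyl (Z)-3-[5-(benzyloxy)-2-hydroxy-4-methoxyphenyl]-2-[(2-oxo-2H-chromen-7-yl)oxy]prop-2-enoate | CCOC(=O)/C(Oc1ccc2ccc(=O)oc2c1)=C/c1cc(OCc2ccccc2)c(OC)cc1O | intermediate
9 | ethyl (E)-3-[5-(benzyloxy)-2-hydroxy-4-methoxyphenyl]-2-[(2-oxo-2H-chromen-7-yl)oxy]prop-2-enoate | CCOC(=O)/C(Oc1ccc2ccc(=O)oc2c1)=C\c1cc(OCc2ccccc2)c(OC)cc1O | intermediate
10 | 6-(benzyloxy)-7-methoxy-3-[(2-oxo-2H-chromen-7-yl)oxy]-2H-chromen-2-one | COc1cc2oc(=O)c(Oc3ccc4ccc(=O)oc4c3)cc2cc1OCc1ccccc1 | intermediate
11 | 6-hydroxy-7-methoxy-3-[(2-oxo-2H-chromen-7-yl)oxy]-2H-chromen-2-one | COc1cc2oc(=O)c(Oc3ccc4ccc(=O)oc4c3)cc2cc1O | target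

## Step count and risks

Total step count: 5. Longest linear sequence: 4 steps (1 → 2 → 4 → 10 → 11, steps 1, 2, 4, 5); the aldehyde branch (step 3) joins at step 4.

Three steps most likely to fail:

**Step 4 (olefination with a free o-hydroxy aldehyde, then photo-isomerisation/lactonisation).** The phenoxide-deactivated aldehyde may react sluggishly, or the Z isomer 8 may resist isomerisation or photodimerise. The fallback sets out from 4 and 7 and enforces the geometry with a tether. The carboxylic ester of 4 alone is saponified (LiOH, THF/H2O, 0 °C, then acid, which also recloses any opened lactone) to 2-(diethoxyphosphoryl)-2-[(2-oxo-2H-chromen-7-yl)oxy]acetic acid F3. The phenol of 7 is acylated with it (EDC·HCl, DMAP, CH2Cl2) to 4-(benzyloxy)-2-formyl-5-methoxyphenyl 2-(diethoxyphosphoryl)-2-[(2-oxo-2H-chromen-7-yl)oxy]acetate F4. An intramolecular HWE (DBU, LiCl, MeCN) can then only give the cis-fused alkene and comes back to the route at 10.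

**Step 2 (carbenoid O–H insertion).** Umbelliferone is poorly soluble, and carbenoid dimerisation or aromatic C–H/Büchner chemistry may compete. The fallback sets out from 3 and builds the same C–O and C–P bonds by ionic and radical chemistry. O-Alkylation with ethyl bromoacetate (K2CO3, acetone) gives ethyl 2-[(2-oxo-2H-chromen-7-yl)oxy]acetate F1. Radical bromination of the captodative OCH2 position (NBS, AIBN, PhCF3, 80 °C) gives ethyl 2-bromo-2-[(2-oxo-2H-chromen-7-yl)oxy]acetate F2. A Michaelis–Arbuzov reaction with P(OEt)3 (neat, 100 °C) comes back to the route at 4.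

**Step 5 (debenzylation of a poorly soluble bis-lactone next to an OMe group).** Compound 10 may be insoluble at −78 °C, or the neighbouring methyl ether may be cleaved on warming. The fallback sets out from 7 and removes the protecting group before the coumarin exists. Hydrogenolysis (H2 1 atm, Pd/C, EtOAc, stopped after one equivalent) gives 2,5-dihydroxy-4-methoxybenzaldehyde F5. F5 is then taken with 4 through the step-4 conditions under argon with extra DBU. The olefination gives ethyl (Z)-3-(2,5-dihydroxy-4-methoxyphenyl)-2-[(2-oxo-2H-chromen-7-yl)oxy]prop-2-enoate F6 and ethyl (E)-3-(2,5-dihydroxy-4-methoxyphenyl)-2-[(2-oxo-2H-chromen-7-yl)oxy]prop-2-enoate F7. Irradiation and lactonisation deliver the target directly, so this fallback comes back to the route at 11.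

## Further compounds

F1 | step 2 | ethyl 2-[(2-oxo-2H-chromen-7-yl)oxy]acetate | CCOC(=O)COc1ccc2ccc(=O)oc2c1
F2 | step 2 | ethyl 2-bromo-2-[(2-oxo-2H-chromen-7-yl)oxy]acetate (racemic) | CCOC(=O)C(Br)Oc1ccc2ccc(=O)oc2c1
F3 | step 4 | 2-(diethoxyphosphoryl)-2-[(2-oxo-2H-chromen-7-yl)oxy]acetic acid (racemic) | CCOP(=O)(OCC)C(Oc1ccc2ccc(=O)oc2c1)C(=O)O
F4 | step 4 | 4-(benzyloxy)-2-formyl-5-methoxyphenyl 2-(diethoxyphosphoryl)-2-[(2-oxo-2H-chromen-7-yl)oxy]acetate (racemic) | CCOP(=O)(OCC)C(Oc1ccc2ccc(=O)oc2c1)C(=O)Oc1cc(OC)c(OCc2ccccc2)cc1C=O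
F5 | step 5 | 2,5-dihydroxy-4-methoxybenzaldehyde | COc1cc(O)c(C=O)cc1O
F6 | step 5 | ethyl (Z)-3-(2,5-dihydroxy-4-methoxyphenyl)-2-[(2-oxo-2H-chromen-7-yl)oxy]prop-2-enoate | CCOC(=O)/C(Oc1ccc2ccc(=O)oc2c1)=C/c1cc(O)c(OC)cc1O
F7 | step 5 | ethyl (E)-3-(2,5-dihydroxy-4-methoxyphenyl)-2-[(2-oxo-2H-chromen-7-yl)oxy]prop-2-enoate | CCOC(=O)/C(Oc1ccc2ccc(=O)oc2c1)=C\c1cc(O)c(OC)cc1O
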